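**Plan**
Numbering follows the two guaianolide halves: unprimed for the diol unit, primed for the ketone unit; the central cyclopentane is C3–C4–C15–C15′–C4′.
Enabling feature: the spiro carbon C4′ is bonded to the C3′ carbonyl of the primed cyclopentanone (C1′–C5′) and to the ring methylene C15′, so a C4′=C15′ cyclopentene can accept a C3′ acyl radical at C4′ and a hydrogen atom at C15′.
Retrosynthesis: cut C3′–C4′ last (acyl radical), then C3–C4′ (alkenylchromium addition to the C3 ketone) and C15–C15′ (Michael addition); the primed half is a 3′,4′-seco keto acid.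
Forward: dehydrocostus lactone is converted into amine-masked dehydrozaluzanin C, which serves twice: one portion is ring-cleaved to the primed half and joined to a second portion, the central cyclopentene is closed, then the primed cyclopentanone with the spiro centre, and both lactones are unmasked.
Stereochemistry: C1, C5, C6, C7 and C1′, C5′, C6′, C7′ come unchanged from dehydrocostus lactone; C4 from α-face oxidation of a silyl enol ether, C3 from the enforced cis ring fusion, C4′ from C5′ through allylic strain in the radical closure.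

Key step: step 13

Assumption: step 1 is taken to give the 3α-alcohol and the amine additions the 11βH adducts; C3 (step 3), C4 of 6 (step 5) and C11/C11′ (step 14) are erased later, so these assignments do not affect the outcome.

Step 1
Reactants: 1 dehydrocostus lactone
Product: 2 3-epizaluzanin C (3α-hydroxydehydrocostus lactone)
Conditions: SeO2 (0.5 equiv), t-BuOOH (2 equiv), CH2Cl2, 0 °C to rt
Reagents that add atoms: SeO2, O=[Se]=O (oxygen carrier); tert-butyl hydroperoxide, CC(C)(C)OO (terminal oxygen source)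
Why: Allylic oxidation with SeO2 (ene reaction, then 2,3-sigmatropic shift) should hydroxylate C3, the secondary allylic position of the C4(15) methylene, on the convex α face, while the electron-poor lactone methylene stays inert.

Step 2
Reactants: 2 3-epizaluzanin C
Product: 3 13-(dimethylamino)-11βH,13-dihydro-3-epizaluzanin C
Conditions: Me2NH (2 M in THF, 3 equiv), MeOH, 0 °C to rt; excess amine removed in vacuo
Reagents that add atoms: dimethylamine, CNC
Why: Aza-Michael addition to the α-methylene lactone, the only electron-poor alkene, masks it against hydride, enolates and radicals.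

Step 3
Reactants: 3 13-(dimethylamino)-11βH,13-dihydro-3-epizaluzanin C
Product: 4 13-(dimethylamino)-11βH,13-dihydrodehydrozaluzanin C (3-oxo-4(15)-ene, lactone methylene masked)
Conditions: MnO2 (activated, excess), CH2Cl2, rt
Reagents that add atoms: none
Why: Allylic alcohol oxidation with MnO2 should give the exocyclic enone, to which the tertiary amine cannot add.

Step 4
Reactants: 4 13-(dimethylamino)-11βH,13-dihydrodehydrozaluzanin C
Product: 6 13-(dimethylamino)-4α-hydroxy-3-oxo-11βH-guai-10(14)-en-12,6α-olide (4β-methyl α-ketol), via potassium enolate 5 (not isolated)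
Conditions: K[(sec-Bu)3BH] (1.05 equiv), THF, −78 °C, inverse addition; then 2-(phenylsulfonyl)-3-phenyloxaziridine (1.3 equiv), −78 to −40 °C; aq NH4Cl
Reagents that add atoms: 2-(phenylsulfonyl)-3-phenyloxaziridine, O=S(=O)(c1ccccc1)N1OC1c1ccccc1
Why: The β-unsubstituted exocyclic enone should be reduced in the 1,4-sense and the regiodefined tetrasubstituted enolate hydroxylated at C4 by the N-sulfonyloxaziridine (conjugate reduction–enolate oxidation), on the convex α face, although this centre is destroyed in step 5.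

Step 5
Reactants: 6 4α-hydroxy-3-oxo α-ketol
Product: 7 13-(dimethylamino)-4-oxo-3,4-seco-11βH-guai-10(14)-en-12,6α-olid-3-oic acid (C1 carries CH2CO2H, C5 carries acetyl, cis)
Conditions: NaIO4 (3 equiv), THF–H2O (pH 7 buffer), rt
Reagents that add atoms: sodium periodate, [Na+].[O-]I(=O)(=O)=O
Why: Periodate cleavage of the tertiary α-ketol should break C3–C4 to the C3 acid and the C4 methyl ketone without touching the alkenes or the C1 and C5 centres.

Step 6
Reactants: 7 seco keto acid
Product: 8 2-(trimethylsilyl)ethyl ester of 7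
Conditions: Me3SiCH2CH2OH (3 equiv), EDC·HCl, DMAP (cat.), CH2Cl2, rt
Reagents that add atoms: 2-(trimethylsilyl)ethanol, C[Si](C)(C)CCO
Why: Carbodiimide (Steglich) esterification gives an ester that should survive enolate, peracid and chromium chemistry and is later cleaved by fluoride without hydrolysis.

Step 7
Reactants: 8 seco keto ester; 4 13-(dimethylamino)-11βH,13-dihydrodehydrozaluzanin C
Product: 11 C15–C15′-linked seco-dimer (3-triethylsilyloxy-3-ene on the unprimed unit; 4′-ketone and 3′-ester on the primed 3′,4′-seco unit), via lithium enolate 9 (not isolated), via adduct lithium enolate 10 (not isolated)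
Conditions: LiN(iPr)2 (1.05 equiv), THF, −78 °C; 4 (1.1 equiv), −78 °C; Et3SiCl (1.5 equiv), −78 to −20 °C; aq NaHCO3
Reagents that add atoms: chlorotriethylsilane, CC[Si](Cl)(CC)CC
Why: Kinetic deprotonation at the methyl group (C15′) gives the less substituted enolate, which should add to the unhindered exocyclic β-carbon C15 of 4 (Michael addition), and O-silylation of the resulting tetrasubstituted enolate fixes the C3=C4 regiochemistry for the later oxidation; no stereocentre is formed.

Step 8
Reactants: 11 silyl enol ether ketone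
Product: 13 (Z)-C4′ alkenyl triflate (OTf on C4′ cis to C15; C3 triethylsilyl enol ether retained), via potassium enolate 12 (not isolated)
Conditions: KN(SiMe3)2 (1.1 equiv), THF, −78 °C; PhNTf2 (1.2 equiv), −78 to 0 °C; aq NH4Cl
Reagents that add atoms: N-phenylbis(trifluoromethanesulfonimide), O=S(=O)(N(c1ccccc1)S(=O)(=O)C(F)(F)F)C(F)(F)F
Why: The base should remove a C15′ proton rather than the hindered C5′–H and give mainly the Z(O)-enolate of this ketone with a branched acyl side, which the triflimide traps as the enol triflate with OTf and C15 cis, as the ring closure requires (kinetic enol triflate formation).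

Step 9
Reactants: 13 (Z)-alkenyl triflate silyl enol ether
Product: 15 4α-hydroxy-3-ketone bearing the (Z)-alkenyl triflate, via silyloxy ketone 14 (not isolated)
Conditions: CF3CO2H (2.05 equiv), CH2Cl2, −40 °C; mCPBA (1.1 equiv), −40 to −10 °C; then HF·pyridine, THF, 0 °C; aq NaHCO3
Reagents that add atoms: 3-chloroperoxybenzoic acid, OOC(=O)c1cccc(Cl)c1
Why: Rubottom oxidation: with both amines held as trifluoroacetate salts the peracid should epoxidise only the electron-rich silyl enol ether, from the convex α face (that of H-5, opposite C6), and silyl migration then fluoride cleavage give the 4α-hydroxy ketone, which sets C4 with C15 on the β face.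

Step 10
Reactants: 15 4α-hydroxy-3-ketone alkenyl triflate
Product: 16 3α,4α-diol with the central cyclopent-15′-ene closed (C3–C4′ bond), 2-(trimethylsilyl)ethyl 3′-ester
Conditions: CrCl2 (8 equiv), NiCl2 (10 mol %), degassed DMF, rt to 45 °C
Reagents that add atoms: none
Why: Nozaki–Hiyama–Kishi reaction in its intramolecular ketone form: zerovalent nickel inserts into the C–OTf bond, transmetalation gives the alkenylchromium, and this adds to the C3 ketone through a five-membered transition state from the β face on which the C15 tether lies, so only the cis-fused diquinane with the 3α-hydroxyl can form.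

Step 11
Reactants: 16 diol ester
Product: 17 C3′ carboxylic acid of 16
Conditions: Bu4NF (3 equiv), THF, 0 °C to rt; aq NH4Cl
Reagents that add atoms: none
Why: Fluoride-induced β-elimination of the 2-(trimethylsilyl)ethyl ester should free the acid without the hydrolytic conditions that would open the lactones.

Step 12
Reactants: 17 C3′ acid
Product: 18 Se-phenyl C3′ selenoester (3α,4α-diol, C4′=C15′ cyclopentene, both lactones as dimethylamine adducts)
Conditions: (PhSe)2 (1.5 equiv), PBu3 (2 equiv), CH2Cl2, rt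
Reagents that add atoms: diphenyl diselenide, c1ccc(cc1)[Se][Se]c1ccccc1
Why: Activation of the carboxylate as an acyloxyphosphonium ion by the phosphine–diselenide pair and attack of phenylselenolate should give the selenoester, with tertiary alcohols and amines not interfering.

Step 13
Reactants: 18 Se-phenyl C3′ selenoester
Product: 19 ainsliadimer A bis(dimethylamine) adduct (13- and 13′-dimethylamino, 11βH, 11′βH)
Conditions: Bu3SnH (1.4 equiv, ca. 0.02 M), AIBN (0.2 equiv), PhH, 80 °C
Reagents that add atoms: none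
Why: Bu3Sn• abstracts the phenylselanyl group and the C3′ acyl radical adds to C4′ of the C4′=C15′ cyclopentene, after which the C15′ radical takes hydrogen from Bu3SnH; this is the established chain cyclization of selenoester-derived acyl radicals onto alkenes to give cyclopentanones. The primed cyclopentanone closes in the 5-exo-trig mode and the spiro centre C4′ is created in the same event. Its configuration follows from the fixed C5′ centre: in the rotamer about C4′–C5′ of least allylic strain H-5′ lies next to the quaternary C3 and C6′ next to H-15′, which places the C1′ tether on the hydroxyl-bearing convex face of the central ring, so C3′ bonds cis to the C3 oxygen. Chemoselectivity is secured because both lactone methylenes are masked as amine adducts and the C10′ methylene could only be reached by 4-exo or 5-endo closure. The less certain requirement is 5-exo rather than 6-endo attack (at C15′), since C4′ is the more substituted terminus; the tether anchored directly on C4′ and the small free C3 hydroxyl, able to hydrogen-bond the acyl oxygen, are relied on here. The stannane concentration is chosen so that cyclization outruns reduction of the acyl radical while the C15′ radical is quenched before a 1,2-acyl shift can set in, and decarbonylation is slow because the acyl carbon carries a primary alkyl group.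

Step 14
Reactants: 19 ainsliadimer A bis(dimethylamine) adduct
Product: 21 ainsliadimer A, via bis(methiodide) 20 (not isolated)
Conditions: MeI (excess), MeOH, rt; evaporate; aq NaHCO3, CH2Cl2, rt
Reagents that add atoms: none
Why: Exhaustive N-methylation followed by bicarbonate-induced E1cB elimination of trimethylamine should restore both α-methylene lactones under conditions too mild for retro-aldol cleavage of the β-hydroxy ketone.

**Compound list**
1 | dehydrocostus lactone | C=C1CC[C@H]2C(=C)CC[C@H]3C(=C)C(=O)O[C@@H]3[C@H]21 | starting material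
2 | 3-epizaluzanin C (3α-hydroxydehydrocostus lactone) | C=C1C(=O)O[C@@H]2[C@@H]3[C@@H](C[C@@H](O)C3=C)C(=C)CC[C@@H]12 | intermediate
3 | 13-(dimethylamino)-11βH,13-dihydro-3-epizaluzanin C | CN(C)C[C@@H]1C(=O)O[C@@H]2[C@@H]3[C@@H](C[C@@H](O)C3=C)C(=C)CC[C@@H]12 | intermediate
4 | 13-(dimethylamino)-11βH,13-dihydrodehydrozaluzanin C | CN(C)C[C@@H]1C(=O)O[C@@H]2[C@@H]3[C@@H](CC(=O)C3=C)C(=C)CC[C@@H]12 | intermediate
5 | potassium C3–C4 enolate from conjugate reduction of 4 (not isolated) | CN(C)C[C@@H]1C(=O)O[C@@H]2[C@@H]3[C@@H](CC([O-])=C3C)C(=C)CC[C@@H]12.[K+] | intermediate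
6 | 13-(dimethylamino)-4α-hydroxy-3-oxo-11βH-guai-10(14)-en-12,6α-olide | CN(C)C[C@@H]1C(=O)O[C@@H]2[C@@H]3[C@@H](CC(=O)[C@@]3(C)O)C(=C)CC[C@@H]12 | intermediate
7 | 13-(dimethylamino)-4-oxo-3,4-seco-11βH-guai-10(14)-en-12,6α-olid-3-oic acid | CN(C)C[C@@H]1C(=O)O[C@@H]2[C@@H](C(C)=O)[C@@H](CC(=O)O)C(=C)CC[C@@H]12 | intermediate
8 | 2-(trimethylsilyl)ethyl ester of 7 | CN(C)C[C@@H]1C(=O)O[C@@H]2[C@@H](C(C)=O)[C@@H](CC(=O)OCC[Si](C)(C)C)C(=C)CC[C@@H]12 | intermediate
9 | lithium enolate of 8 at the methyl (C15′) terminus (not isolated) | CN(C)C[C@@H]1C(=O)O[C@@H]2[C@@H](C(=C)[O-])[C@@H](CC(=O)OCC[Si](C)(C)C)C(=C)CC[C@@H]12.[Li+] | intermediate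
10 | lithium C3 enolate of the Michael adduct (not isolated) | CN(C)C[C@@H]1C(=O)O[C@@H]2[C@@H]3[C@@H](CC([O-])=C3CCC(=O)[C@H]4[C@@H](CC(=O)OCC[Si](C)(C)C)C(=C)CC[C@H]5[C@H](CN(C)C)C(=O)O[C@@H]54)C(=C)CC[C@@H]12.[Li+] | intermediate
11 | C15–C15′-linked seco-dimer, C3 triethylsilyl enol ether, C4′ ketone | CN(C)C[C@@H]1C(=O)O[C@@H]2[C@@H]3[C@@H](CC(O[Si](CC)(CC)CC)=C3CCC(=O)[C@H]4[C@@H](CC(=O)OCC[Si](C)(C)C)C(=C)CC[C@H]5[C@H](CN(C)C)C(=O)O[C@@H]54)C(=C)CC[C@@H]12 | intermediate
12 | potassium (Z)-C4′ enolate of 11 (not isolated) | CN(C)C[C@@H]1C(=O)O[C@@H]2[C@@H]3[C@@H](CC(O[Si](CC)(CC)CC)=C3C/C=C(\[O-])[C@H]4[C@@H](CC(=O)OCC[Si](C)(C)C)C(=C)CC[C@H]5[C@H](CN(C)C)C(=O)O[C@@H]54)C(=C)CC[C@@H]12.[K+] | intermediate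
13 | (Z)-C4′ alkenyl triflate with C3 triethylsilyl enol ether | CN(C)C[C@@H]1C(=O)O[C@@H]2[C@@H]3[C@@H](CC(O[Si](CC)(CC)CC)=C3C/C=C(\OS(=O)(=O)C(F)(F)F)[C@H]4[C@@H](CC(=O)OCC[Si](C)(C)C)C(=C)CC[C@H]5[C@H](CN(C)C)C(=O)O[C@@H]54)C(=C)CC[C@@H]12 | intermediate
14 | 4α-triethylsilyloxy-3-ketone alkenyl triflate (not isolated) | CN(C)C[C@@H]1C(=O)O[C@@H]2[C@@H]3[C@@H](CC(=O)[C@]3(O[Si](CC)(CC)CC)C/C=C(\OS(=O)(=O)C(F)(F)F)[C@H]4[C@@H](CC(=O)OCC[Si](C)(C)C)C(=C)CC[C@H]5[C@H](CN(C)C)C(=O)O[C@@H]54)C(=C)CC[C@@H]12 | intermediate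
15 | 4α-hydroxy-3-ketone (Z)-alkenyl triflate | CN(C)C[C@@H]1C(=O)O[C@@H]2[C@@H]3[C@@H](CC(=O)[C@]3(O)C/C=C(\OS(=O)(=O)C(F)(F)F)[C@H]4[C@@H](CC(=O)OCC[Si](C)(C)C)C(=C)CC[C@H]5[C@H](CN(C)C)C(=O)O[C@@H]54)C(=C)CC[C@@H]12 | intermediate
16 | 3α,4α-diol with closed central cyclopent-15′-ene, 2-(trimethylsilyl)ethyl 3′-ester | CN(C)C[C@@H]1C(=O)O[C@@H]2[C@@H]3[C@@H](C[C@@]4(O)[C@]3(O)CC=C4[C@H]5[C@@H](CC(=O)OCC[Si](C)(C)C)C(=C)CC[C@H]6[C@H](CN(C)C)C(=O)O[C@@H]65)C(=C)CC[C@@H]12 | intermediate
17 | C3′ carboxylic acid of 16 | CN(C)C[C@@H]1C(=O)O[C@@H]2[C@@H]3[C@@H](C[C@@]4(O)[C@]3(O)CC=C4[C@H]5[C@@H](CC(=O)O)C(=C)CC[C@H]6[C@H](CN(C)C)C(=O)O[C@@H]65)C(=C)CC[C@@H]12 | intermediate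
18 | Se-phenyl C3′ selenoester (radical precursor) | CN(C)C[C@@H]1C(=O)O[C@@H]2[C@@H]3[C@@H](C[C@@]4(O)[C@]3(O)CC=C4[C@H]5[C@@H](CC(=O)[Se]c6ccccc6)C(=C)CC[C@H]6[C@H](CN(C)C)C(=O)O[C@@H]65)C(=C)CC[C@@H]12 | intermediate
19 | ainsliadimer A bis(dimethylamine) adduct | CN(C)C[C@@H]1C(=O)O[C@@H]2[C@@H]3[C@@H](C[C@@]4(O)[C@]3(O)CC[C@]43C(=O)C[C@H]4C(=C)CC[C@H]5[C@H](CN(C)C)C(=O)O[C@@H]5[C@H]43)C(=C)CC[C@@H]12 | intermediate
20 | bis(trimethylammonium) diiodide of 19 (not isolated) | C[N+](C)(C)C[C@@H]1C(=O)O[C@@H]2[C@@H]3[C@@H](C[C@@]4(O)[C@]3(O)CC[C@]43C(=O)C[C@H]4C(=C)CC[C@H]5[C@H](C[N+](C)(C)C)C(=O)O[C@@H]5[C@H]43)C(=C)CC[C@@H]12.[I-].[I-] | intermediate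
21 | ainsliadimer A | C=C1C(=O)O[C@@H]2[C@@H]3[C@@H](C[C@@]4(O)[C@]3(O)CC[C@]43C(=O)C[C@H]4C(=C)CC[C@H]5C(=C)C(=O)O[C@@H]5[C@H]43)C(=C)CC[C@@H]12 | target

**Step count and risks**
Total steps: 14. Longest linear sequence: 14 steps (1 to 21; steps 1–3 supply compound 4 for both halves).

Step 13 (most at risk). The acyl radical may bond to the less substituted C15′ in the 6-endo mode, or the C15′ radical may ring-expand by 1,2-acyl shift, so that the spiro centre is not formed. The fallback leaves the radical route at 2 and makes the C3–C4′ bond by aldol chemistry instead. MnO2 oxidation of 2 would give dehydrozaluzanin C F1. Its hetero-Diels–Alder dimerisation (neat, with a hydrogen-bond donor such as a 1,1′-bi-2-naphthol, mild warming) would join O3′ to C4 and C15′ to C15 in the spiro-dihydropyran dimer F2. Aqueous HCl in THF would hydrolyse the enol ether to the 4α-hydroxy 3,3′-diketone F3. DBU in CH2Cl2 would then close C4′ onto the C3 ketone, and the route is rejoined at 21.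

Step 10. The alkenylchromium may be protonated (loss of the triflate to C–H) before it adds to the hindered, fully substituted α-hydroxy ketone. The fallback sets out from 15: Miyaura borylation (B2pin2, PdCl2(PPh3)2, PPh3, KOPh, toluene, 50 °C) would give the alkenyl pinacol boronate F4 with retention of geometry. A [Rh(cod)OH]2-catalysed intramolecular 1,2-addition of the alkenylrhodium to the C3 ketone (dioxane–H2O, 60 °C) would then return to the route at 16.

Step 7. Proton transfer among the enolates, 1,2-addition, or enolisation toward C5′ followed by β-elimination of the C6′ lactone oxygen may erode the anionic Michael addition. The fallback sets out from 8: the kinetic triethylsilyl enol ether F5 would be isolated (LiN(iPr)2, Et3SiCl, THF, −78 °C) and added to 4 in a Mukaiyama–Michael reaction. For this, both amines are first protonated with HN(SO2CF3)2 and Et3SiOSO2CF3 (10 mol %) is used in CH2Cl2 at −78 °C; silyl transfer delivers the C3 silyl enol ether directly, and the route is rejoined at 11.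

**Further compounds**
F1 | step 13 | dehydrozaluzanin C | C=C1C(=O)O[C@@H]2[C@@H]3[C@@H](CC(=O)C3=C)C(=C)CC[C@@H]12
F2 | step 13 | spiro-dihydropyran dimer (O3′–C4 and C15′–C15 bonds, C4 oxygen α) | C=C1C(=O)O[C@@H]2[C@@H]3[C@@H](CC(=O)[C@]34CCC5=C(O4)C[C@H]6C(=C)CC[C@H]7C(=C)C(=O)O[C@@H]7[C@@H]56)C(=C)CC[C@@H]12
F3 | step 13 | 4α-hydroxy 3,3′-diketone (C4′–H, enolisable, configuration at C4′ not fixed) | C=C1C(=O)O[C@@H]2[C@@H]3[C@@H](CC(=O)[C@]3(O)CCC4C(=O)C[C@H]5C(=C)CC[C@H]6C(=C)C(=O)O[C@@H]6[C@@H]45)C(=C)CC[C@@H]12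
F4 | step 10 | alkenyl pinacol boronate of 15 (boron on C4′ cis to C15) | CN(C)C[C@@H]1C(=O)O[C@@H]2[C@@H]3[C@@H](CC(=O)[C@]3(O)C/C=C(\B4OC(C)(C)C(C)(C)O4)[C@H]4[C@@H](CC(=O)OCC[Si](C)(C)C)C(=C)CC[C@H]5[C@H](CN(C)C)C(=O)O[C@@H]54)C(=C)CC[C@@H]12
F5 | step 7 | kinetic triethylsilyl enol ether of 8 | CN(C)C[C@@H]1C(=O)O[C@@H]2[C@@H](C(=C)O[Si](CC)(CC)CC)[C@@H](CC(=O)OCC[Si](C)(C)C)C(=C)CC[C@@H]12
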